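In a one-step world, free catalyst and partner turn each substrate into its product at a rate proportional to that substrate. Here is a flask to test that picture on, with two earlier runs.

| setting | Tuesday's | Friday's | flask |
|---|---|---|---|
| left-handed substrate | 2 mM | 2 mM | 2.0 mM |
| right-handed substrate | 2 mM | 2 mM | 2.0 mM |
| partner | 6 mM (fed, over 4.0 s) | 6 mM (fed, over 4.0 s) | 6.00 mM (fed, over 4.0 s) |
| racemization catalyst | 2 µM | 2 µM | 2.0 µM |
| precatalyst | 0.95 µM | 3.8 µM | 1.9 µM |
| remark | run made earlier | run made earlier |  |
| time |  |  | 2.5 min |

| run | time / min | left-handed product / % | right-handed product / % |
|---|---|---|---|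
| Tuesday's | 0.167 | 20.8 | 10.9 |
| Tuesday's | 0.500 | 32.5 | 17.9 |
| Tuesday's | 0.833 | 32.8 | 18.9 |
| Tuesday's | 1.33 | 31.5 | 19.1 |
| Tuesday's | 2.00 | 32.8 | 19.1 |
| Tuesday's | 2.50 | 32.8 | 18.2 |
| Friday's | 0.417 | 46.6 | 33.1 |
| Friday's | 0.833 | 46.6 | 33.7 |
| Friday's | 1.33 | 46.4 | 33.0 |
| Friday's | 1.50 | 46.8 | 33.3 |
| Friday's | 2.00 | 46.1 | 34.1 |
| Friday's | 2.50 | 47.3 | 33.8 |

(readings scatter by 0.5 percentage points)

- free catalyst is single-handed; left-handed substrate and right-handed substrate are mirror images of each other, charged as a racemate, each of them at the stated concentration
- an excess is below zero if the other one leads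

1. left-handed product and right-handed product together, in percent of the left-handed substrate and right-handed substrate charged together, at 2.5 min
2. excess of left-handed product over right-handed product in the product at 2.5 min
3. whether the exchange between left-handed substrate and right-handed substrate keeps pace with the reaction: how far the product's excess at 2.5 min gets from its value without exchange to its value with instant exchange (above 80 % keeps pace, below 20 % hardly takes part, else lags behind)

Suppose partner and free catalyst, however they vary in time, enter both rates alike; the ratio of the rates then integrates in closed form. Call minus the logarithm of a substrate's unreacted part its exposure. Without exchange: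

s = exposure of left-handed substrate / exposure of right-handed substrate

Each substrate is half of the charge, so the flat readings give the exposures. Means from 0.833 min on for Tuesday's run and from 0.417 min on for Friday's run:

Tuesday's run: left-handed product 32.5 %, right-handed product 18.8 %, exposures 1.05 and 0.472, s = 2.22

Friday's run: left-handed product 46.6 %, right-handed product 33.5 %, exposures 2.70 and 1.11, s = 2.43

Carry their mean, 2.33: the selectivity factor, the left-handed exposure over the right-handed one.

Now take the extremes. Without exchange, the rule above holds and the product's excess falls as conversion rises. With instant exchange, the products stand at s to one, an excess of 39.9 % at any conversion. Tuesday's excess is 26.6 % and Friday's 16.4 %, both lower than that, and Friday's is lower still. So you place the flask near the no-exchange end.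

Its precatalyst, 1.9 µM, is the geometric midpoint of the two runs, 1.90 µM. Assuming a steady power law, take the geometric mean of the right-handed exposures:

exposure = 0.724, yield 66.5 %, excess 22.5 %

The forecast, reckoned apart from this and differing from it slightly, says 67 %, 22 % and hardly takes part: a constant s “fits no meaningful exchange”.

The flask gives 66.3 %, 22.5 % and hardly takes part, 6.4 % of the way to the instant-exchange excess.

    partner + free catalyst + left-handed substrate → free catalyst + left-handed product (k = 8.46 × 10⁷ M⁻² s⁻¹)
    partner + racemization catalyst → spent catalyst (k = 12.4 M⁻¹ s⁻¹)
    partner + free catalyst + right-handed substrate → free catalyst + right-handed product (k = 3.81 × 10⁷ M⁻² s⁻¹)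
    precatalyst → free catalyst (k = 0.0517 s⁻¹)
    partner → decomposed reagent (k = 0.0972 s⁻¹)
    left-handed substrate + racemization catalyst ⇌ right-handed substrate + racemization catalyst, rate k6*[racemization catalyst]*[left-handed substrate] forward; the back reaction follows from the equilibrium constant (k = 3710 M⁻¹ s⁻¹)

Through s, the flask's right-handed product of 25.7 % gives 40.7 % of left-handed product, and 40.6 % stands there. The neighbouring flask, the same but with 3.6 mM of partner, holds 15.5 % of right-handed product at 2.50 min. Through s, that gives 28.9 % of left-handed product and an excess of 30.2 %. That neighbouring flask's simulated excess is 29.4 %.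

The numbers in the tables are calculated for substances that don't exist; noise was put on by code.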